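Early times look ordinary here: starting material and coupling partner join to target, with the coupling partner charged in excess of the starting material in each flask.

| flask | starting material | coupling partner | target | time |
|---|---|---|---|---|
| red | 100 mM | 300 mM |  |  |
| grey | 50.0 mM | 250 mM |  |  |
| violet | 200 mM | 300 mM |  |  |
| amber | 100 mM | 300 mM | 80.0 mM | 73 h |

- red run (time / h: [target] / mM): 4.2: 7.8; 13: 13.8; 24: 22.3; 38: 26.5; 55: 33.9; 73: 38.6
- grey run (time / h: [target] / mM): 4.2: 3.3; 13: 5.4; 24: 15.0; 38: 11.6; 55: 16.2; 73: 20.5
- violet run (time / h: [target] / mM): 4.2: 9.3; 13: 23.2; 24: 39.7; 38: 52.2; 55: 65.8; 73: 72.1

(each reading ± 2 mM)

- how the opening rate goes with [coupling partner] round the charge of the red run: the exponent of the rate at two percent of starting material gone to target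
- how the opening rate goes with [starting material] round the charge of the red run: the exponent of the rate at two percent of starting material gone to target (one fixed amount of target, the same in the runs compared)
- target in the amber run at 73 h, as a share of the starting material charged

- Overall: starting material + coupling partner -> target.
- Constant volume, constant temperature.
- Readings of a species count what is bound in complexes too.
- "The second partner" is coupling partner.
- An order is taken over about fifteen percent of the charge, up and down.
- A share of target counts the target that was charged too.

Two numbers do not go together. Taken together, the red and violet runs make target at 2.58 mM h⁻¹ over the first 24 h, but at 0.611 mM h⁻¹ between 55 h and 73 h. That is a quarter of the opening pace, yet the target at 73 h accounts for just 36.9% of the starting material charged.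

The shares suggest a way out. At 73 h the red run holds 38.6% of its starting material charged as target and the violet run 36.0%, although violet was charged 200 mM against 100 mM, so the order in starting material reads as one. This reckoning freezes the coupling partner (the pseudo-first-order picture) and supposes that target is consumed as it forms, with the two steps taken as equal by choice. The share standing as target at time t is then kt·exp(−kt). Its ratio between 24 h and 73 h, pooled over red and violet, gives 0.0109 h⁻¹. This k is the turnover constant, the fraction of starting material, and equally of target, that turns in an hour while the coupling partner stands frozen.

For the amber run, this reckoning keeps 45.2% of the charged target at 73 h and adds the new target to it, which gives a share of 72.1%. The grey run differs from the red run in both charges, but with an order of one in starting material its share against red's speaks of the coupling partner, 250 mM against 300 mM. Read so, the shares give an order of 1.34 at 13 h and −0.331 at 73 h. The pair is scattered, and this reckoning loosely takes 0.5 between them.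

The forecast differs: 1 in coupling partner, 0.9 in starting material and 97% for amber, weighing “product inhibition, reversibility or catalyst death”.

The simulation gives 0.59 in coupling partner, 1.0 in starting material and 73.8% for amber.

    starting material + coupling partner → target (0.2927 L mol⁻¹ h⁻¹)
    starting material + 2 coupling partner → target + coupling partner (0.8676 L² mol⁻² h⁻¹)
    2 coupling partner ⇌ idle reagent dimer, settled at all times (96.70 L mol⁻¹)
    target + coupling partner → side product (0.3143 L mol⁻¹ h⁻¹)

In the violet run, the target made comes to a quarter of the charge at 32.0 h, where the turnover constant gives 24.6%. In the amber run, the constant's 72.1% stands beside the simulated 73.8%. Because of the step from target and coupling partner to side product, the amber run ends at 73.8%; with that step taken away, it stands at 136%.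

The earlier runs and the new flask come from a simulation with made-up constants; the scatter is artificial.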